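## Structural features

The target is a humulane-type sesquiterpenoid built on a single eleven-membered carbocycle, numbered here from C1 (the carbon bearing CO2H) through C2 (=CH), C3, C4, C5 (C=CH2), C6 (CHOH), C7, C8 (CMe2), C9 and C10 (CH–O-isovaleryl) to C11. C1=C2 is a trisubstituted enoic-acid double bond of E configuration, which places the ring bonds C2–C3 and C1–C11 cis, so it is a cis-cycloalkene. C5 carries an exocyclic methylidene and is directly flanked by the allylic carbinol C6 (S); C10 (S) carries the isovalerate and is γ to the carboxyl carbon. The two stereocentres are 1,5-related across the quaternary C8 and neither has a stereocentre next to it, so neither can be set by relay from the other. Fragile points are the isovalerate (the acid must be unmasked without hydrolysis), the secondary allylic alcohol (ionisable in strong acid), a free C10–OH next to an unhindered C1 ester (lactonisation), and any C10 ketone, which is β,γ-unsaturated and can pull C1=C2 into conjugation. The real difficulty is the medium ring itself, which must be made with a defined trisubstituted enoate geometry and with the methylidene–carbinol pair in place, together with the two remote stereocentres. The key step exploits the arc C6–C7–C8(Me2)–C9–C10 with oxygen on C6 and C10, which is the skeleton of dimedone with C5 as its C-2: an imagined transannular bond C5–C10 turns the ring into a cyclohexane (C5–C10) fused to a cycloheptene (C10, C11, C1–C5), and in that bicycle the C10 oxygen, C5 and the exocyclic CH2 form the 1,3-array of a γ-hydroxy sulfonate, ready for fragmentation.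

## Logic of the disconnections

19 from 17: only O–Si (C6) and O–C(tert-butyl) (carboxyl) are cut. Both masks come off without base or protic acid, so the isovalerate and the allylic alcohol survive. The demand is an ester that can be removed beside a second ester, hence tert-butyl.

17 from 16 from 15: the acyl C–O bond at C10 is cut, then the C10–H bond. This leaves 15 with a single stereocentre (C6). The demand is heavy: the reduction must choose one face of a ketone flanked by two CH2 groups, which calls for an enzyme and not a small reagent.

15 from 13 (key disconnection): the bond C5–C10, absent in the target, is re-formed; the methylidene CH2 becomes CH2OTs and the C10 ketone a tertiary alcohol. In one sentence: the eleven-membered ring is released by Grob fragmentation of the ring-fusion bond of the 6/7-fused γ-hydroxy tosylate 13. The gain is that the medium ring is never closed end to end; it is the perimeter of two common rings. The methylidene arises in the same step, the enoate geometry is inherited from a seven-membered ring, and the two ring-fusion centres need no control because both become sp2. The demand is that fragmentation beats oxetane formation and that the alkoxide at the future C10 is the only electron donor.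

13 from 12: the C=C of the seven-membered ring is cut into two terminal alkenes. The gain is a monocyclic cyclohexane carrying two vicinal tethers. The demand is that metathesis engages a 1,1-disubstituted acrylate; a seven-membered ring can only give the ring-cis alkene that the target needs.

12 from 9 and 10: the bond between the carbinol carbon (future C10) and the allylic CH2 (future C11) is cut. This removes the whole C11–C1(CO2R) unit as the purchasable C4 building block 10. The demand is addition to a hindered ketone without lactonisation onto the ester.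

9 from 7: the C–H bond at the future C6 (and O–Si) is cut. This leads back to an achiral dione with a mirror plane, so the only absolute stereochemical event before the ring expansion is an enantiotopic-group-selective reduction. The demand is face selectivity at the carbonyl only; the relative configuration at the quaternary carbon is irrelevant.

7 from 5: the bond from the quaternary carbon to its CH2O group is cut (aldol with formaldehyde), together with O–S. The gain is a 2-monoalkyl-1,3-dione. The demand is C-alkylation, not O-alkylation, which formaldehyde secures.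

5 from 1 and 2: the bond from C-2 of the dione to the side chain is cut (conjugate addition), and the terminal C=CH2 is traced back to the aldehyde of 2. Both starting materials are commodity chemicals. The demand is mono-addition, secured by the hemiacetal form of the adduct.

## Other disconnections considered

Alternative 1: the route that comes to mind first cuts C5–C6 and closes the ring by an intramolecular Nozaki–Hiyama–Kishi coupling. The seco iodo-aldehyde A1 (vinyl iodide at C5, aldehyde at C6) would give the macrocyclic allylic alcohol A2, the tert-butyl ester of the target. The chosen plan is preferred on three grounds. The closure forms an eleven-membered ring end to end, with the transannular strain of the medium ring in the transition state and the need for high dilution. The configuration at C6 would have to come from 1,5-induction by C10 across the quaternary C8, for which no conformational basis exists, so a mixture with the C6 epimer of A2 is to be expected. A1 itself needs a separate stereoselective synthesis of the E-enoate, of C10 and of the 2-iodoalkene, which should make that route longer.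

Alternative 2: cut C1=C2 and close the ring by ring-closing metathesis of the acyclic triene A3, again aiming at A2. Metathesis would have to join a terminal alkene and a 1,1-disubstituted, electron-poor acrylate in a medium ring, a slow closure that competes with dimerisation. The geometry of the new trisubstituted double bond is not enforced in an eleven-membered ring, where cis and trans cycloalkenes are of similar strain. The chosen plan performs the same metathesis in a seven-membered ring, where only the required ring-cis isomer can form, and enlarges the ring afterwards with the geometry intact. A3 also needs both stereocentres set independently on an open chain.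

Alternative 3: cut C3–C4 and reconnect C1–C6, that is, an anionic oxy-Cope ring expansion (7 to 11) of the 1,2-dialkenylcycloheptanol A4 to the cycloundecenone A5. The [3,3] shift turns C6 into a carbonyl carbon, so that stereocentre is lost and must be rebuilt by a later ketone reduction. It also delivers C5 as a methyl-bearing sp3 carbon, so the methylidene must be created by a further oxidation-state adjustment. The enoate geometry depends on the chair or boat transition state and therefore on the relative configuration of two adjacent fully substituted carbons of A4. A4 is a cycloheptane that is not available from a simple ring, whereas the chosen bicycle grows from dimedone.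

Key step: step 9

Remark: 1, 2 and 10 are taken as catalogue chemicals. The two ring-fusion carbons in 8, 9 and 12–14 are deliberately left uncontrolled (no descriptor in the SMILES), because step 9 converts both into sp2 carbons.

## Route

Step 1
Reactants: 1 dimedone (5,5-dimethylcyclohexane-1,3-dione); 2 acrolein (prop-2-enal)
Product: 3 2-hydroxy-7,7-dimethyl-2,3,4,6,7,8-hexahydro-5H-chromen-5-one (racemic lactol)
Conditions: H2O, rt
Reagents that add atoms: none
Why: Michael addition of the strongly enolised 1,3-dione to acrolein, which proceeds in water without added base; the adduct is held as the cyclic hemiacetal, which suppresses a second addition, and its racemic hemiacetal centre disappears in step 2.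

Step 2
Reactants: 3 2-hydroxy-7,7-dimethyl-2,3,4,6,7,8-hexahydro-5H-chromen-5-one
Product: 5 2-(but-3-en-1-yl)-5,5-dimethylcyclohexane-1,3-dione, via open-chain aldehyde 4 (not isolated)
Conditions: Ph3PCH3Br (3 equiv), KOtBu (3 equiv), THF, 0 °C → rt; then 1 M HCl
Reagents that add atoms: methyltriphenylphosphonium bromide, C[P+](c1ccccc1)(c1ccccc1)c1ccccc1.[Br-]
Why: Wittig methylenation of a lactol; the first equivalent of ylide deprotonates the vinylogous acid and opens the hemiacetal to the aldehyde 4 (as its dione enolate), whose aldehyde is olefinated while the delocalised dione anion is inert to the ylide.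

Step 3
Reactants: 5 2-(but-3-en-1-yl)-5,5-dimethylcyclohexane-1,3-dione
Product: 6 2-(but-3-en-1-yl)-2-(hydroxymethyl)-5,5-dimethylcyclohexane-1,3-dione
Conditions: 37% aq. HCHO (excess), Et3N (cat.), THF, rt
Reagents that add atoms: formaldehyde, C=O
Why: Aldol hydroxymethylation of a 2-alkyl-1,3-dione at C-2, the standard entry to 2-alkyl-2-hydroxymethyl-1,3-diones; C-attack gives the stable quaternary product whereas O-attack is reversible, and excess formaldehyde with only a weak amine keeps the retro-aldol equilibrium on the product side. Compound 6 is achiral (mirror plane through C-2 and C-5).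

Step 4
Reactants: 6 2-(but-3-en-1-yl)-2-(hydroxymethyl)-5,5-dimethylcyclohexane-1,3-dione
Product: 7 [1-(but-3-en-1-yl)-4,4-dimethyl-2,6-dioxocyclohexyl]methyl 4-methylbenzenesulfonate
Conditions: TsCl, pyridine, DMAP (cat.), CH2Cl2, 0 °C → rt
Reagents that add atoms: 4-methylbenzenesulfonyl chloride, Cc1ccc(cc1)S(=O)(=O)Cl
Why: Sulfonylation of a primary alcohol; the neighbouring carbon is quaternary, so neither E2 nor E1cB loss of tosylate is possible, and the neopentyl sulfonate is inert to SN2 in the steps that follow.

Step 5
Reactants: 7 [1-(but-3-en-1-yl)-4,4-dimethyl-2,6-dioxocyclohexyl]methyl 4-methylbenzenesulfonate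
Product: 8 [(2S)-1-(but-3-en-1-yl)-2-hydroxy-4,4-dimethyl-6-oxocyclohexyl]methyl 4-methylbenzenesulfonate (mixture of C-1 epimers)
Conditions: (R)-2-methyl-CBS-oxazaborolidine (20 mol %), catecholborane (1.1 equiv), toluene, −78 → −40 °C; pH 7 buffer work-up
Reagents that add atoms: none
Why: CBS reduction used as an enantiotopic-group desymmetrisation of a 2,2-disubstituted cyclohexane-1,3-dione; in the catalyst–borane–ketone complex the quaternary C-1 flank acts as the large group and CH2-3 as the small one, so the (R)-catalyst should deliver hydride to the face that gives the (S)-carbinol at whichever carbonyl reacts. The cis/trans mixture at C-1 is harmless because C-1 becomes sp2 in step 9; catecholborane at low temperature spares the terminal alkene, and a neutral work-up avoids retro-aldol cleavage of the β-hydroxy ketone.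

Step 6
Reactants: 8 [(2S)-1-(but-3-en-1-yl)-2-hydroxy-4,4-dimethyl-6-oxocyclohexyl]methyl 4-methylbenzenesulfonate
Product: 9 [(2S)-1-(but-3-en-1-yl)-4,4-dimethyl-6-oxo-2-{[tri(propan-2-yl)silyl]oxy}cyclohexyl]methyl 4-methylbenzenesulfonate
Conditions: TIPSOTf, 2,6-lutidine, CH2Cl2, −78 → 0 °C
Reagents that add atoms: triisopropylsilyl trifluoromethanesulfonate, CC(C)[Si](OS(=O)(=O)C(F)(F)F)(C(C)C)C(C)C
Why: Silylation of a hindered secondary alcohol with a silyl triflate and a hindered pyridine base; the ether stops this oxygen from acting as a fragmentation or retro-aldol donor later, and TIPS is chosen because it should not undergo O→O transfer to the tertiary alkoxide of step 9.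

Step 7
Reactants: 9 [(2S)-1-(but-3-en-1-yl)-4,4-dimethyl-6-oxo-2-{[tri(propan-2-yl)silyl]oxy}cyclohexyl]methyl 4-methylbenzenesulfonate; 10 tert-butyl 2-(bromomethyl)prop-2-enoate
Product: 12 tert-butyl 2-{[(3S)-2-(but-3-en-1-yl)-1-hydroxy-5,5-dimethyl-2-{[(4-methylbenzenesulfonyl)oxy]methyl}-3-{[tri(propan-2-yl)silyl]oxy}cyclohexyl]methyl}prop-2-enoate (mixture at C-1 and C-2), via allylzinc bromide 11 (not isolated)
Conditions: Zn dust (activated), THF, 0 °C → rt; sat. aq. NH4Cl
Reagents that add atoms: none
Why: Barbier-type addition of a 2-(alkoxycarbonyl)allylzinc reagent to a ketone through a six-membered cyclic transition state, a reagent class that adds to hindered ketones; the tert-butyl ester slows attack of the tertiary zinc alkoxide on the ester, and the zinc alkoxide is too weak a donor to trigger fragmentation. The new carbinol centre forms as a mixture and is deleted in step 9.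

Step 8
Reactants: 12 tert-butyl 2-{[(3S)-2-(but-3-en-1-yl)-1-hydroxy-5,5-dimethyl-2-{[(4-methylbenzenesulfonyl)oxy]methyl}-3-{[tri(propan-2-yl)silyl]oxy}cyclohexyl]methyl}prop-2-enoate
Product: 13 tert-butyl (1S)-4a-hydroxy-3,3-dimethyl-9a-{[(4-methylbenzenesulfonyl)oxy]methyl}-1-{[tri(propan-2-yl)silyl]oxy}-2,3,4,4a,5,8,9,9a-octahydro-1H-benzo[7]annulene-6-carboxylate (mixture at C-4a and C-9a)
Conditions: second-generation Grubbs catalyst (5 mol %), CH2Cl2 (0.01 M), 40 °C
Reagents that add atoms: none
Why: Ring-closing metathesis; the catalyst loads on the terminal butenyl alkene and closes onto the 1,1-disubstituted acrylate to give a seven-membered trisubstituted enoate, helped by the two fully substituted carbons that hold the tethers gauche in both diastereomers. A seven-membered ring admits only the ring-cis double bond, which is the geometry (E in the target) that is needed.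

Step 9
Reactants: 13 tert-butyl (1S)-4a-hydroxy-3,3-dimethyl-9a-{[(4-methylbenzenesulfonyl)oxy]methyl}-1-{[tri(propan-2-yl)silyl]oxy}-2,3,4,4a,5,8,9,9a-octahydro-1H-benzo[7]annulene-6-carboxylate
Product: 15 tert-butyl (1E,6S)-8,8-dimethyl-5-methylidene-10-oxo-6-{[tri(propan-2-yl)silyl]oxy}cycloundec-1-ene-1-carboxylate, via potassium alkoxide 14 (not isolated)
Conditions: KHMDS (1.05 equiv), THF, −78 → 0 °C; AcOH, −78 °C
Reagents that add atoms: none
Why: Grob (Wharton-type) 1,3-fragmentation of a γ-hydroxy sulfonate: deprotonation gives the tertiary alkoxide 14, whose oxygen lone pair pushes into the C4a–C9a bond (C10–C5 of the target) as that bond, antiperiplanar to CH2–OTs, expels tosylate, so that C4a becomes the ketone and C9a with its exocyclic CH2 becomes the methylidene in one concerted event. The closest known reaction type is the base-induced fragmentation of cyclic 1,3-diol monosulfonates to medium-ring keto-olefins. No ring is closed by bond formation: the eleven-membered ring is the perimeter of the 6/7-fused bicycle and is set free by cleavage of the shared bond, so the entropic and transannular cost of an end-to-end closure is not paid. No stereocentre is created; the two uncontrolled ring-fusion centres are destroyed, so every diastereomer of 13 converges on 15, C-1 (C-6 of 15) is a spectator that keeps its S configuration, and the ring-cis C6=C7 bond is carried over unchanged as the (1E)-enoate. The step needs fragmentation to beat intramolecular O-alkylation: the nucleofugal carbon is neopentylic and the oxetane would be a strained oxa[5.4.2]propellane, whereas the freely rotating CH2–OTs can always reach the antiperiplanar alignment and cleavage relieves the congestion of the fully substituted C4a–C9a bond. The alkoxide must also be the only donor: the C-1 oxygen is capped as a TIPS ether, and the tert-butyl ester cannot lactonise onto the alkoxide because the lactone would place C6=C7 at a bridgehead. One equivalent of a non-nucleophilic base and a cold acidic quench keep the new β,γ-unsaturated ketone from sliding into conjugation.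

Step 10
Reactants: 15 tert-butyl (1E,6S)-8,8-dimethyl-5-methylidene-10-oxo-6-{[tri(propan-2-yl)silyl]oxy}cycloundec-1-ene-1-carboxylate
Product: 16 tert-butyl (1E,6S,10S)-10-hydroxy-8,8-dimethyl-5-methylidene-6-{[tri(propan-2-yl)silyl]oxy}cycloundec-1-ene-1-carboxylate
Conditions: ketoreductase (selected from a panel for the 10S alcohol), NADP+ (cat.), i-PrOH, phosphate buffer pH 7.0/DMSO, 30 °C
Reagents that add atoms: none
Why: Biocatalytic carbonyl reduction by a ketoreductase (NADPH-dependent alcohol dehydrogenase) with isopropanol as terminal reductant; the active site, not a small reagent, should tell apart the two CH2 flanks (one leading to the planar enoate, the other to the neopentyl CMe2) and set C-10 under catalyst control, independent of the remote C-6. The neutral aqueous medium prevents both double-bond migration in the β,γ-unsaturated ketone and lactonisation of the product onto the tert-butyl ester.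

Step 11
Reactants: 16 tert-butyl (1E,6S,10S)-10-hydroxy-8,8-dimethyl-5-methylidene-6-{[tri(propan-2-yl)silyl]oxy}cycloundec-1-ene-1-carboxylate
Product: 17 tert-butyl (1E,6S,10S)-8,8-dimethyl-5-methylidene-10-[(3-methylbutanoyl)oxy]-6-{[tri(propan-2-yl)silyl]oxy}cycloundec-1-ene-1-carboxylate
Conditions: isovaleric anhydride, Et3N, DMAP (cat.), CH2Cl2, 0 °C → rt
Reagents that add atoms: 3-methylbutanoic anhydride, CC(C)CC(=O)OC(=O)CC(C)C
Why: DMAP-catalysed acyl transfer to the only free hydroxyl, with retention at C-10; acylation of an unhindered secondary alcohol should be faster than its lactonisation onto the bulky tert-butyl ester.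

Step 12
Reactants: 17 tert-butyl (1E,6S,10S)-8,8-dimethyl-5-methylidene-10-[(3-methylbutanoyl)oxy]-6-{[tri(propan-2-yl)silyl]oxy}cycloundec-1-ene-1-carboxylate
Product: 19 (1E,6S,10S)-6-hydroxy-8,8-dimethyl-5-methylidene-10-[(3-methylbutanoyl)oxy]cycloundec-1-ene-1-carboxylic acid (the target), via trimethylsilyl ester 18 (not isolated)
Conditions: TMSOTf, 2,6-lutidine, CH2Cl2, 0 °C; then HF·pyridine, THF, 0 °C → rt
Reagents that add atoms: none
Why: Silyl triflate with 2,6-lutidine converts the tert-butyl ester into the silyl ester 18 by loss of isobutene without free protic acid, so the allylic C-6 oxygen is not exposed to ionising conditions; buffered fluoride then cleaves the silyl ester and the TIPS ether while leaving the isovalerate, which has no free hydroxyl near enough for acyl migration.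

## Compound list

1 | dimedone (5,5-dimethylcyclohexane-1,3-dione) | CC1(C)CC(=O)CC(=O)C1 | starting material
2 | acrolein (prop-2-enal) | C=CC=O | starting material
3 | 2-hydroxy-7,7-dimethyl-2,3,4,6,7,8-hexahydro-5H-chromen-5-one (racemic) | CC1(C)CC(=O)C2=C(C1)OC(O)CC2 | intermediate
4 | 3-(4,4-dimethyl-2,6-dioxocyclohexyl)propanal (open-chain aldehyde, not isolated) | CC1(C)CC(=O)C(CCC=O)C(=O)C1 | intermediate
5 | 2-(but-3-en-1-yl)-5,5-dimethylcyclohexane-1,3-dione | C=CCCC1C(=O)CC(C)(C)CC1=O | intermediate
6 | 2-(but-3-en-1-yl)-2-(hydroxymethyl)-5,5-dimethylcyclohexane-1,3-dione | C=CCCC1(CO)C(=O)CC(C)(C)CC1=O | intermediate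
7 | [1-(but-3-en-1-yl)-4,4-dimethyl-2,6-dioxocyclohexyl]methyl 4-methylbenzenesulfonate | C=CCCC1(COS(=O)(=O)c2ccc(C)cc2)C(=O)CC(C)(C)CC1=O | intermediate
8 | [(2S)-1-(but-3-en-1-yl)-2-hydroxy-4,4-dimethyl-6-oxocyclohexyl]methyl 4-methylbenzenesulfonate (C-1 epimers) | C=CCCC1(COS(=O)(=O)c2ccc(C)cc2)[C@@H](O)CC(C)(C)CC1=O | intermediate
9 | [(2S)-1-(but-3-en-1-yl)-4,4-dimethyl-6-oxo-2-{[tri(propan-2-yl)silyl]oxy}cyclohexyl]methyl 4-methylbenzenesulfonate (C-1 epimers) | C=CCCC1(COS(=O)(=O)c2ccc(C)cc2)[C@@H](O[Si](C(C)C)(C(C)C)C(C)C)CC(C)(C)CC1=O | intermediate
10 | tert-butyl 2-(bromomethyl)prop-2-enoate | C=C(CBr)C(=O)OC(C)(C)C | starting material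
11 | [2-(tert-butoxycarbonyl)prop-2-en-1-yl]zinc bromide (not isolated) | C=C(C[Zn]Br)C(=O)OC(C)(C)C | intermediate
12 | tert-butyl 2-{[(3S)-2-(but-3-en-1-yl)-1-hydroxy-5,5-dimethyl-2-{[(4-methylbenzenesulfonyl)oxy]methyl}-3-{[tri(propan-2-yl)silyl]oxy}cyclohexyl]methyl}prop-2-enoate (mixture at C-1 and C-2) | C=CCCC1(COS(=O)(=O)c2ccc(C)cc2)[C@@H](O[Si](C(C)C)(C(C)C)C(C)C)CC(C)(C)CC1(O)CC(=C)C(=O)OC(C)(C)C | intermediate
13 | tert-butyl (1S)-4a-hydroxy-3,3-dimethyl-9a-{[(4-methylbenzenesulfonyl)oxy]methyl}-1-{[tri(propan-2-yl)silyl]oxy}-2,3,4,4a,5,8,9,9a-octahydro-1H-benzo[7]annulene-6-carboxylate (mixture at C-4a and C-9a) | Cc1ccc(cc1)S(=O)(=O)OCC12CC/C=C(/C(=O)OC(C)(C)C)CC2(O)CC(C)(C)C[C@@H]1O[Si](C(C)C)(C(C)C)C(C)C | intermediate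
14 | potassium 4a-alkoxide of 13 (not isolated) | Cc1ccc(cc1)S(=O)(=O)OCC12CC/C=C(/C(=O)OC(C)(C)C)CC2([O-])CC(C)(C)C[C@@H]1O[Si](C(C)C)(C(C)C)C(C)C.[K+] | intermediate
15 | tert-butyl (1E,6S)-8,8-dimethyl-5-methylidene-10-oxo-6-{[tri(propan-2-yl)silyl]oxy}cycloundec-1-ene-1-carboxylate | C=C1CC/C=C(/C(=O)OC(C)(C)C)CC(=O)CC(C)(C)C[C@@H]1O[Si](C(C)C)(C(C)C)C(C)C | intermediate
16 | tert-butyl (1E,6S,10S)-10-hydroxy-8,8-dimethyl-5-methylidene-6-{[tri(propan-2-yl)silyl]oxy}cycloundec-1-ene-1-carboxylate | C=C1CC/C=C(/C(=O)OC(C)(C)C)C[C@@H](O)CC(C)(C)C[C@@H]1O[Si](C(C)C)(C(C)C)C(C)C | intermediate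
17 | tert-butyl (1E,6S,10S)-8,8-dimethyl-5-methylidene-10-[(3-methylbutanoyl)oxy]-6-{[tri(propan-2-yl)silyl]oxy}cycloundec-1-ene-1-carboxylate | C=C1CC/C=C(/C(=O)OC(C)(C)C)C[C@@H](OC(=O)CC(C)C)CC(C)(C)C[C@@H]1O[Si](C(C)C)(C(C)C)C(C)C | intermediate
18 | trimethylsilyl (1E,6S,10S)-8,8-dimethyl-5-methylidene-10-[(3-methylbutanoyl)oxy]-6-{[tri(propan-2-yl)silyl]oxy}cycloundec-1-ene-1-carboxylate (not isolated) | C=C1CC/C=C(/C(=O)O[Si](C)(C)C)C[C@@H](OC(=O)CC(C)C)CC(C)(C)C[C@@H]1O[Si](C(C)C)(C(C)C)C(C)C | intermediate
19 | (1E,6S,10S)-6-hydroxy-8,8-dimethyl-5-methylidene-10-[(3-methylbutanoyl)oxy]cycloundec-1-ene-1-carboxylic acid | C=C1CC/C=C(/C(=O)O)C[C@@H](OC(=O)CC(C)C)CC(C)(C)C[C@@H]1O | target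

## Step count and least certain steps

Total step count: 12. Longest linear sequence: 12 steps (1 to 19).

**Step 9 (key step).** The most likely failure is intramolecular O-alkylation (oxetane closure) running ahead of fragmentation. The second is proton transfer from C-11 of the product to unreacted alkoxide, which lets the ring double bond migrate into conjugation with the new ketone. The fallback replaces the concerted fragmentation by a retro-aldol/E1cB sequence driven by an enolate. It sets out from 13: HF·pyridine removes the silyl group to give the diol tert-butyl (1S)-1,4a-dihydroxy-3,3-dimethyl-9a-{[(4-methylbenzenesulfonyl)oxy]methyl}-2,3,4,4a,5,8,9,9a-octahydro-1H-benzo[7]annulene-6-carboxylate F1. Dess–Martin oxidation of the secondary hydroxyl gives the keto alcohol tert-butyl 4a-hydroxy-3,3-dimethyl-9a-{[(4-methylbenzenesulfonyl)oxy]methyl}-1-oxo-2,3,4,4a,5,8,9,9a-octahydro-1H-benzo[7]annulene-6-carboxylate F2. DBU in CH2Cl2 should then cleave the same ring-fusion bond by retro-aldol reaction, and the enolate so formed expels tosylate to give the achiral macrocycle tert-butyl (1E)-8,8-dimethyl-5-methylidene-6,10-dioxocycloundec-1-ene-1-carboxylate F3. Reduction of the conjugated C-6 carbonyl with the (R)-CBS catalyst and catecholborane at −78 °C (the alkenyl flank as the large group; chemoselectivity over the C-10 ketone secured by stoichiometry and temperature) gives tert-butyl (1E,6S)-6-hydroxy-8,8-dimethyl-5-methylidene-10-oxocycloundec-1-ene-1-carboxylate F4. Silylation as in step 6 returns to the route at 15.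

**Step 10.** The most likely failure is insufficient face discrimination, or no turnover, with a large lipophilic ketone whose two flanks both begin with CH2. Slow lactonisation of the hydroxy ester during a long incubation is a second concern. The fallback gives up catalyst control and uses both epimers. It sets out from 15: NaBH4 in MeOH at −40 °C gives 16 together with its epimer tert-butyl (1E,6S,10R)-10-hydroxy-8,8-dimethyl-5-methylidene-6-{[tri(propan-2-yl)silyl]oxy}cycloundec-1-ene-1-carboxylate F5, which are diastereomers and separable. 16 goes on through step 11 with retention. F5 is esterified with isovaleric acid under Mitsunobu conditions (PPh3, DIAD) with inversion, so both streams rejoin the route at 17.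

**Step 5.** The most likely failures are competing hydroboration of the terminal alkene, erosion of enantioface selection if the two flanks of the carbonyl are not read as large and small, and over-reduction. The fallback moves the enantioselective event to the end, where the substrate is achiral. It sets out from 7: mono-allylation with 10 (indium, aqueous THF, so that no basic alkoxide persists) gives racemic tert-butyl 2-{[2-(but-3-en-1-yl)-1-hydroxy-5,5-dimethyl-2-{[(4-methylbenzenesulfonyl)oxy]methyl}-3-oxocyclohexyl]methyl}prop-2-enoate F6. Ring-closing metathesis as in step 8 gives the keto alcohol F2 as a racemate. The sequence then follows the fallback above through the diketone F3 and the allylic alcohol F4, and returns to the route at 15.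

**Step 7.** The most likely failures are slow addition to a ketone that is flanked by a quaternary carbon and shielded by an axial methyl group and the silyl ether, and attack of the zinc alkoxide on the ester to give a spiro-lactone that can no longer undergo the metathesis. The fallback changes the order and uses the neighbouring hydroxyl instead of masking it. It sets out from 8: allylation with 10 before silylation (indium, aqueous THF; less shielded carbonyl, activated by the adjacent hydroxyl, product protonated at once) gives the diol tert-butyl 2-{[(3S)-2-(but-3-en-1-yl)-1,3-dihydroxy-5,5-dimethyl-2-{[(4-methylbenzenesulfonyl)oxy]methyl}cyclohexyl]methyl}prop-2-enoate F7. TIPSOTf with 2,6-lutidine at −78 °C should silylate only the secondary hydroxyl, which returns to the route at 12.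

## Further compounds

F1 | step 9 | tert-butyl (1S)-1,4a-dihydroxy-3,3-dimethyl-9a-{[(4-methylbenzenesulfonyl)oxy]methyl}-2,3,4,4a,5,8,9,9a-octahydro-1H-benzo[7]annulene-6-carboxylate | Cc1ccc(cc1)S(=O)(=O)OCC12CC/C=C(/C(=O)OC(C)(C)C)CC2(O)CC(C)(C)C[C@@H]1O
F2 | step 9 | tert-butyl 4a-hydroxy-3,3-dimethyl-9a-{[(4-methylbenzenesulfonyl)oxy]methyl}-1-oxo-2,3,4,4a,5,8,9,9a-octahydro-1H-benzo[7]annulene-6-carboxylate | Cc1ccc(cc1)S(=O)(=O)OCC12CC/C=C(/C(=O)OC(C)(C)C)CC2(O)CC(C)(C)CC1=O
F3 | step 9 | tert-butyl (1E)-8,8-dimethyl-5-methylidene-6,10-dioxocycloundec-1-ene-1-carboxylate | C=C1CC/C=C(/C(=O)OC(C)(C)C)CC(=O)CC(C)(C)CC1=O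
F4 | step 9 | tert-butyl (1E,6S)-6-hydroxy-8,8-dimethyl-5-methylidene-10-oxocycloundec-1-ene-1-carboxylate | C=C1CC/C=C(/C(=O)OC(C)(C)C)CC(=O)CC(C)(C)C[C@@H]1O
F5 | step 10 | tert-butyl (1E,6S,10R)-10-hydroxy-8,8-dimethyl-5-methylidene-6-{[tri(propan-2-yl)silyl]oxy}cycloundec-1-ene-1-carboxylate | C=C1CC/C=C(/C(=O)OC(C)(C)C)C[C@H](O)CC(C)(C)C[C@@H]1O[Si](C(C)C)(C(C)C)C(C)C
F6 | step 5 | tert-butyl 2-{[2-(but-3-en-1-yl)-1-hydroxy-5,5-dimethyl-2-{[(4-methylbenzenesulfonyl)oxy]methyl}-3-oxocyclohexyl]methyl}prop-2-enoate (racemic) | C=CCCC1(COS(=O)(=O)c2ccc(C)cc2)C(=O)CC(C)(C)CC1(O)CC(=C)C(=O)OC(C)(C)C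
F7 | step 7 | tert-butyl 2-{[(3S)-2-(but-3-en-1-yl)-1,3-dihydroxy-5,5-dimethyl-2-{[(4-methylbenzenesulfonyl)oxy]methyl}cyclohexyl]methyl}prop-2-enoate | C=CCCC1(COS(=O)(=O)c2ccc(C)cc2)[C@@H](O)CC(C)(C)CC1(O)CC(=C)C(=O)OC(C)(C)C
A1 | alternative 1 | tert-butyl (2E)-2-{(2S)-4,4-dimethyl-2-[(3-methylbutanoyl)oxy]-6-oxohexyl}-6-iodohepta-2,6-dienoate | C=C(I)CC/C=C(/C(=O)OC(C)(C)C)C[C@@H](OC(=O)CC(C)C)CC(C)(C)CC=O
A2 | alternative 1 | tert-butyl (1E,6S,10S)-6-hydroxy-8,8-dimethyl-5-methylidene-10-[(3-methylbutanoyl)oxy]cycloundec-1-ene-1-carboxylate | C=C1CC/C=C(/C(=O)OC(C)(C)C)C[C@@H](OC(=O)CC(C)C)CC(C)(C)C[C@@H]1O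
A3 | alternative 2 | tert-butyl (4S,8S)-8-hydroxy-6,6-dimethyl-2,9-dimethylidene-4-[(3-methylbutanoyl)oxy]tridec-12-enoate | C=CCCC(=C)[C@@H](O)CC(C)(C)C[C@H](OC(=O)CC(C)C)CC(=C)C(=O)OC(C)(C)C
A4 | alternative 3 | tert-butyl (6S)-1-ethenyl-2-hydroxy-4,4-dimethyl-2-(prop-1-en-2-yl)-6-{[tri(propan-2-yl)silyl]oxy}cycloheptane-1-carboxylate | C=CC1(C(=O)OC(C)(C)C)C[C@@H](O[Si](C(C)C)(C(C)C)C(C)C)CC(C)(C)CC1(O)C(C)=C
A5 | alternative 3 | tert-butyl (1E,10S)-5,8,8-trimethyl-6-oxo-10-{[tri(propan-2-yl)silyl]oxy}cycloundec-1-ene-1-carboxylate | CC1CC/C=C(/C(=O)OC(C)(C)C)C[C@@H](O[Si](C(C)C)(C(C)C)C(C)C)CC(C)(C)CC1=O
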